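**Remarks on the chemistry**

- Numbering used throughout: C1(=O), C2(OMe), C3(H), C4(=O), C4a, C5(H), C6(CH2Ar), C7(CH3), C8(aryl), C8a. Ring A is the quinone ring and ring B the benzenoid ring.
- Orientation check: only the 2-bromo-6-methoxy isomer of the quinone places the methoxy group next to the carbonyl that ends up peri to the C8 aryl group; the 2-bromo-5-methoxy isomer would give the 3-methoxy series. The 2,6-isomer is used.
- Assumption: both phenols are carried as triisopropylsilyl ethers instead of tert-butyldimethylsilyl ethers, because the route passes a catalytic alkoxide step and an aqueous phosphate step; the silyl groups are spectators in the cycloaddition.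
- Assumption: the target is achiral (the C8–aryl axis is taken to rotate freely), so intermediates 14 and 15 are handled as racemates.

## Structural features

Larreantin is a 2-methoxy-1,4-naphthoquinone: ring A (C1(=O), C2(OMe), C3(H), C4(=O)) is the quinone ring and ring B (C4a, C5 to C8, C8a) the benzenoid ring, the two sharing the C4a–C8a bond. Ring B is pentasubstituted, with H at C5, a 4-hydroxy-3-methoxybenzyl group at C6, a methyl group at C7 and a 4-hydroxy-3-methoxyphenyl group bonded directly to C8, peri to the C1 carbonyl. The molecule has no stereogenic centre, so no stereocentres stand next to each other; the only stereo-element is the C8–aryl axis between the C7 methyl group and the C1 carbonyl, and it needs no control. The fragile groups are the methoxyquinone (a vinylogous ester and conjugate acceptor, sensitive to nucleophiles, strong base and reductants), the two guaiacyl phenols, and the doubly benzylic C6–CH2, which with a free para-hydroxyl can be oxidised through a quinone methide. The real difficulty is regiochemical: four different groups must stand in a fixed order around ring B and in a fixed relation to the single methoxy group of ring A, since the C8 aryl group and the C2 methoxy group flank the same carbonyl, C1. The key step uses the fact that C5–C6–C7–C8 with their substituents form a 1-aryl-2-methyl-3-benzylbuta-1,3-diene, while C4a=C8a together with ring A is one C=C bond of a methoxy-1,4-benzoquinone. A bromine atom on the future C8a orients the [4+2] addition and then leaves as HBr, so ring A keeps the quinone oxidation level and ring B needs only a tautomerisation and a two-electron oxidation to become aromatic.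

## Logic of the disconnections

**18 to 17.** Two O–Si bonds are cut and no skeletal bond. The free phenols are acidic and oxidisable and would interfere with the organometallic steps, the cycloaddition and the oxidation of ring A. The gain is that every earlier intermediate is neutral and non-phenolic. The forward step must unmask both phenols without touching the C2 methoxy quinone, which calls for buffered fluoride.

**17 to 15.** No carbon–carbon bond is cut; two hydrogens are returned to C5 and C8, turning aromatic ring B into a cyclohexa-1,4-diene fused to the quinone. This exposes the cyclohexene retron (C6=C7 flanked by C5 and C8) and turns an aromatic substitution problem into an alkene addition problem. The forward step must move the hydrogens from C5 and C8 to the carbonyl oxygens (giving 16) and then remove two electrons, without oxidising the diarylmethane CH2 or the protected guaiacyl rings.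

**15 to 9 and 13.** The bonds C8–C8a and C4a–C5 are cut after formal return of HBr across C4a=C8a (14). This is the retro-[4+2] step; bromine sits on C8a because there it activates, orients and serves as the leaving group that sets the oxidation level. The 27-carbon skeleton falls into a 20-carbon diene carrying all four substituents of ring B and a seven-carbon ring A piece, with no stereocentre to carry. The forward step must choose the brominated C=C of 13 over the methoxylated one, must bond the aryl-bearing diene terminus to the bromine-bearing carbon, and must lose HBr without exposing 9 or the silyl ethers to acid.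

**13 to 12 to 10.** First the oxidation level of ring A is lowered (quinone to hydroquinone), then the C4–O bond is exchanged for a C–CHO bond. This traces ring A to a cheap, correctly substituted benzaldehyde in which bromine and methoxy already flank the phenol oxygen that becomes C1=O. The forward steps are an aryl migration to peroxide oxygen and a mild two-electron oxidation.

**9 to 5 and 8.** The central sigma bond of the diene (C6–C7 in the final numbering) is cut between two sp2 carbons. Both halves then carry a preformed alkene of defined geometry and are joined by cross-coupling under nearly neutral conditions. This avoids a carbonyl-based assembly, which would need a 4-silyloxybenzyl organometallic (prone to Wurtz-type homocoupling) and a basic methylenation of an enolisable benzyl ketone. The two halves are of similar size and both come from 2. The forward step must proceed with retention at both alkenes and must not shift the exocyclic C=C into conjugation.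

**5 to 4, then 4 to 2 and 3.** A C–B and a C–H bond are removed from the same face of the alkene, then the aryl–C(sp) bond is cut. The trisubstituted alkene geometry is reduced to the regiochemistry of a syn addition to an aryl alkyl alkyne. The forward steps need boron on the methyl-bearing carbon and an aryl–alkyne coupling on an electron-rich bromide.

**8 to 2 and 6 (through 7), and 2 to 1.** The aryl–CH2 bond is cut so that the nucleophile is an aryl, not a benzyl, organometallic and the electrophile a bifunctional C3 unit whose vinylic bromide survives. The final cut is the O–Si bond of 2. The forward steps need chemoselective reaction at the allylic C–Br of 6 and a silyl ether that tolerates magnesium.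

## Other disconnections considered

**Alternative 1:** The cut runs through C6–C7 and C8–C8a, with the C6 and C7 substituents tied together temporarily as a lactone. Forward, the 3-arylpropargyl (E)-2,4,5-trimethoxycinnamate A1 would be heated in nitrobenzene. The styrene unit (the cinnamate C=C plus one aromatic C=C of the trimethoxyphenyl ring) would act as diene and the aryl alkyne as dienophile in an intramolecular dehydro-Diels–Alder reaction; loss of H2 to the solvent would give the arylnaphthalene lactone A2.
- In its favour: the ester tether fixes the orientation by connectivity, A1 comes from one esterification of two simple halves, ring B emerges already aromatic, and ring A travels as a robust 1,2,4-trimethoxyarene.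
- Against it here: after the key step neither C6 nor C7 carries the right group. The lactone carbonyl on C6 must become a CH2–aryl group (partial reduction, aryl addition, benzylic deoxygenation) and the C7–CH2–O must be reduced to CH3. The 1,4-dimethoxy pattern must then be oxidised to the quinone, for instance with (NH4)2Ce(NO3)6, in a molecule with two further electron-rich rings and a diarylmethane CH2, and the methoxymethyl ether removed. The thermal step must also break the aromaticity of a trimethoxyphenyl ring in the transition state and must dehydrogenate, not stop at a dihydronaphthalene.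
- Comparison: on regiocontrol this alternative is the better plan (connectivity instead of orbital control). On substrate robustness it is at least the equal (no sensitive diene, no quinone dienophile). On mechanism both are [4+2] processes, but the chosen one pairs an electron-rich diene with an electron-poor quinone at moderate temperature, whereas A1 would need forcing conditions. On step economy the chosen plan is clearly better: its cycloaddition installs all four ring B substituents and leaves two steps, whereas some six to eight operations would follow A2.

**Alternative 2:** The cut is C8–C8a alone; ring B is closed by electrophilic cyclisation and the C6 and C7 groups come later. Forward, ICl would activate the alkyne of the ynone A3, the free ortho carbon of the trimethoxyphenyl ring (C8a) would attack the aryl-bearing alkyne carbon in a 6-endo-dig closure, and enolisation would give the iodonaphthol A4.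
- In its favour: mild conditions, an aromatic ring B at once, and two orthogonal handles exactly at C7 (iodide) and C6 (hydroxyl, via a sulfonate) for successive methyl and benzyl cross-couplings. For analogue work this modularity makes it the better plan.
- Against it here: the attacking carbon C8a is activated by one ortho methoxy group only, while the ipso carbon C4a lies ortho and para to two methoxy groups, so dearomatising ipso attack (spirocyclisation) or plain addition of ICl to the electron-poor ynone may compete. A3 is also a conjugate acceptor with an acidic benzylic CH2. The C7 iodide is flanked by the C8 aryl group and the C6 oxygen, so both couplings are hindered, and the benzylation needs a 4-alkoxybenzyl organometallic, a class prone to homocoupling. Oxidative demethylation to the quinone and debenzylation (hydrogenolysis would reduce the quinone and require re-oxidation) still follow.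
- Comparison: on structure the fixed regiochemistry is the equal or the better of the chosen plan, and it shares the absence of stereochemical issues. On mechanism it forms one C–C bond by a cationic closure where the cycloaddition forms two. On step economy about five steps would follow A4 against two after 15, and the approach to A3 is no shorter than that to 9, so the chosen plan is shorter.

**Alternative 3:** The cut is C4a–C4 and C4–C3, with carbon monoxide supplying C4; ring B is a preformed pentasubstituted benzene. Forward, the iodoaryl 2-methoxy enone A5 with Pd(PPh3)4, Et3N and CO would undergo oxidative addition at C4a–I, CO insertion, 6-endo acylpalladation of the enone terminus and beta-hydride elimination, closing ring A directly as the quinone, O,O-dibenzyl larreantin A6.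
- In its favour: the quinone ring is made at the correct oxidation level with the methoxy group placed by connectivity, no late oxidation of an electron-rich arene is needed (the equal of the chosen plan on that point), and only one step would follow the key step against two (the better on that count).
- Against it here: the whole regiochemical problem moves into the synthesis of A5, a benzene with five contiguous different substituents including a hindered ortho-iodoaryl ketone and a polymerisable 2-methoxy enone, which would take many more steps than the five leading to 9. The acylpalladium species must add 6-endo and not 5-exo, which would leave an alkylpalladium without a beta-hydrogen. Debenzylation by hydrogenolysis would reduce the quinone, and Lewis-acid debenzylation would endanger the three methyl ethers.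
- Comparison: on structure the chosen plan creates ring B and its substitution pattern in one convergent step, whereas this one needs that pattern beforehand. On mechanism the chosen plan relies on a thermal pericyclic step, this one on a multi-event palladium cascade with a regiochemical branch point. On overall step economy the chosen plan is better, although the end-game of the alternative is shorter.

Key step: step 8

## Route

Step 1
Reactants: 1 4-bromo-2-methoxyphenol
Product: 2 (4-bromo-2-methoxyphenoxy)triisopropylsilane
Conditions: i-Pr3SiCl (1.1 equiv), imidazole (2 equiv), DMF, 23 °C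
Reagents that add atoms: chlorotriisopropylsilane, CC(C)[Si](Cl)(C(C)C)C(C)C
Why: Standard silylation of a phenol with a silyl chloride and imidazole; the bulky triisopropylsilyl ether is chosen to survive magnesium, catalytic alkoxide and aqueous phosphate in the following steps.

Step 2
Reactants: 2 (4-bromo-2-methoxyphenoxy)triisopropylsilane; 3 propyne
Product: 4 [2-methoxy-4-(prop-1-yn-1-yl)phenoxy]triisopropylsilane
Conditions: 3 (THF solution, 3 equiv), Pd(PhCN)2Cl2 (3 mol %), P(t-Bu)3·HBF4 (6 mol %), CuI (2 mol %), i-Pr2NH (2 equiv), dioxane, 23 → 45 °C, sealed tube
Reagents that add atoms: none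
Why: Sonogashira coupling of an aryl bromide with a terminal alkyne; the bulky electron-rich phosphine allows oxidative addition into the electron-rich bromide near room temperature, and the silyl ether is inert to the secondary amine.

Step 3
Reactants: 4 [2-methoxy-4-(prop-1-yn-1-yl)phenoxy]triisopropylsilane
Product: 5 (Z)-2-{1-[3-methoxy-4-(triisopropylsilyloxy)phenyl]prop-1-en-2-yl}-4,4,5,5-tetramethyl-1,3,2-dioxaborolane (aryl cis to methyl, trans to boron)
Conditions: B2pin2 (1.1 equiv), CuCl (5 mol %), P(p-tol)3 (6 mol %), NaOt-Bu (10 mol %), MeOH (2 equiv), THF, 23 °C
Reagents that add atoms: bis(pinacolato)diboron, CC1(C)OB(OC1(C)C)B1OC(C)(C)C(C)(C)O1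
Why: Copper-catalysed formal hydroboration of an aryl alkyl alkyne: the copper boryl species adds syn with copper on the aryl-bearing carbon (stabilised benzylic-type C–Cu) and boron on the methyl-bearing carbon, and methanol protonates the C–Cu bond with retention. The resulting aryl-trans-to-boron geometry is the one the E diene requires.

Step 4
Reactants: 2 (4-bromo-2-methoxyphenoxy)triisopropylsilane; 6 2,3-dibromoprop-1-ene
Product: 8 [4-(2-bromoprop-2-en-1-yl)-2-methoxyphenoxy]triisopropylsilane, via arylmagnesium bromide 7 (not isolated)
Conditions: Mg turnings (1.3 equiv), THF, 50 °C; then added to 6 (1.5 equiv), CuI (5 mol %), THF, −20 → 0 °C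
Reagents that add atoms: none
Why: Grignard formation from the aryl bromide followed by copper-catalysed allylic substitution; only the allylic C–Br of 6 reacts (direct and allylic-transposed attack give the same product) and the vinylic C–Br is kept for the next coupling. The nucleophile is an aryl and not a benzyl organometallic, which avoids homocoupling.

Step 5
Reactants: 5 (Z)-alkenylboronate; 8 [4-(2-bromoprop-2-en-1-yl)-2-methoxyphenoxy]triisopropylsilane
Product: 9 (E)-1-[3-methoxy-4-(triisopropylsilyloxy)phenyl]-3-[3-methoxy-4-(triisopropylsilyloxy)benzyl]-2-methylbuta-1,3-diene
Conditions: Pd(dppf)Cl2 (5 mol %), K3PO4 (3 equiv), THF/H2O (10:1), 60 °C, argon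
Reagents that add atoms: none
Why: Suzuki–Miyaura coupling of an alkenylboronate with an alkenyl bromide; oxidative addition, transmetalation and reductive elimination all proceed with retention, so the geometry of 5 becomes the E geometry of 9. Phosphate in wet THF is mild enough to leave the aryl silyl ethers and the skipped diene unchanged.

Step 6
Reactants: 10 5-bromovanillin
Product: 12 2-bromo-6-methoxybenzene-1,4-diol, via aryl formate 11 (not isolated)
Conditions: H2O2 (30% aq., 1.3 equiv), NaOH (1 M aq., 2.2 equiv), 0 → 23 °C, N2; then HCl (1 M) to pH 2
Reagents that add atoms: hydrogen peroxide, OO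
Why: Dakin oxidation of a para-hydroxybenzaldehyde: hydroperoxide adds to the aldehyde, the electron-rich aryl group migrates to oxygen to give formate 11, and this is saponified in the same flask; exclusion of air keeps the hydroquinone from oxidising in base.

Step 7
Reactants: 12 2-bromo-6-methoxybenzene-1,4-diol
Product: 13 2-bromo-6-methoxy-1,4-benzoquinone
Conditions: FeCl3 (2.5 equiv), H2O/MeCN, 23 °C
Reagents that add atoms: none
Why: Two-electron oxidation of a hydroquinone to the para-quinone by trivalent iron in aqueous medium; the quinone is stable to the acidic conditions.

Step 8
Reactants: 9 (E)-diene; 13 2-bromo-6-methoxy-1,4-benzoquinone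
Product: 15 racemic 2-methoxy-7-methyl-8-[3-methoxy-4-(triisopropylsilyloxy)phenyl]-6-[3-methoxy-4-(triisopropylsilyloxy)benzyl]-5,8-dihydronaphthalene-1,4-dione, via cis-fused bromo adduct 14 (not isolated)
Conditions: 9 (1.1 equiv), 13 (1.0 equiv), NaHCO3 (powder, 2 equiv), toluene, 23 → 60 °C, argon, dark
Reagents that add atoms: none
Why: This is a thermal Diels–Alder reaction of normal electron demand: the electron-rich diene 9, in the s-cis conformation favoured by its 2,3-disubstitution and with the E aryl group pointing outward, adds suprafacially to the brominated C=C of 13, forming C8–C8a and C4a–C5 in one concerted, asynchronous event and closing the six-membered ring B by [4+2] annulation. The closest known reaction type is the cycloaddition of bromo- and methoxy-substituted benzoquinones with 1-aryl or 1-oxy dienes followed by dehydrohalogenation. Site selectivity is needed and is secured by the methoxy group, which makes its own C=C a vinylogous ester and a poor dienophile, so only the brominated C=C reacts. Orientation is needed and is secured twice over: the largest HOMO coefficient of 9 lies on the unsubstituted CH2 terminus remote from the aryl group, and the largest LUMO coefficient of 13 lies on the bromine-free carbon, which is beta to the carbonyl that receives no donation from the methoxy group and is also the carbon favoured by the bromine substituent, so the aryl-bearing carbon bonds to the bromine-bearing carbon, the future C8a. Adduct 14 has three stereocentres, the cis ring fusion (H on C4a, Br on C8a) following from suprafacial addition and the C8 configuration from the endo transition state, but none needs control because all are racemic and transient. 14 then enolises at C4a–H towards C4=O and expels bromide from C8a (E1cB), restoring the ene-dione as 15, while NaHCO3 takes up the HBr so that neither 9 nor the silyl ethers meet acid. C8 of 15 is formed racemic and is erased in step 9, and any 16 or 17 formed by onward reaction in the flask is simply carried into that step.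

Step 9
Reactants: 15 racemic 5,8-dihydronaphthalene-1,4-dione
Product: 17 O,O'-bis(triisopropylsilyl)larreantin, via naphthalene-1,4-diol 16 (not isolated)
Conditions: Et3N (0.2 equiv), CH2Cl2, 23 °C, argon; then Ag2O (2 equiv), MgSO4, 23 °C
Reagents that add atoms: none
Why: Amine-catalysed prototropic isomerisation of the 5,8-dihydro-1,4-naphthoquinone (loss of the doubly activated C8–H and C5–H, reprotonation on oxygen) gives the aromatic naphthalene-1,4-diol 16, driven by aromatisation of both rings; Ag2O then oxidises the hydroquinone to the quinone. With the phenols silylated, the guaiacyl rings and the diarylmethane CH2 are not attacked by this mild oxidant.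

Step 10
Reactants: 17 O,O'-bis(triisopropylsilyl)larreantin
Product: 18 larreantin
Conditions: Bu4NF (2.5 equiv), AcOH (3 equiv), THF, 0 °C
Reagents that add atoms: none
Why: Fluoride-induced cleavage of aryl silyl ethers, fast because phenoxide is a good leaving group from silicon; acetic acid protonates the phenoxide as it forms, so the methoxyquinone never meets a strong base or nucleophile.

## Compound list

1 | 4-bromo-2-methoxyphenol | COc1cc(Br)ccc1O | starting material
2 | (4-bromo-2-methoxyphenoxy)triisopropylsilane | COc1cc(Br)ccc1O[Si](C(C)C)(C(C)C)C(C)C | intermediate
3 | propyne | CC#C | starting material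
4 | [2-methoxy-4-(prop-1-yn-1-yl)phenoxy]triisopropylsilane | CC#Cc1ccc(O[Si](C(C)C)(C(C)C)C(C)C)c(OC)c1 | intermediate
5 | (Z)-2-{1-[3-methoxy-4-(triisopropylsilyloxy)phenyl]prop-1-en-2-yl}-4,4,5,5-tetramethyl-1,3,2-dioxaborolane | C/C(=C\c1ccc(O[Si](C(C)C)(C(C)C)C(C)C)c(OC)c1)B1OC(C)(C)C(C)(C)O1 | intermediate
6 | 2,3-dibromoprop-1-ene | C=C(Br)CBr | starting material
7 | [3-methoxy-4-(triisopropylsilyloxy)phenyl]magnesium bromide | COc1cc([Mg]Br)ccc1O[Si](C(C)C)(C(C)C)C(C)C | intermediate (not isolated)
8 | [4-(2-bromoprop-2-en-1-yl)-2-methoxyphenoxy]triisopropylsilane | C=C(Br)Cc1ccc(O[Si](C(C)C)(C(C)C)C(C)C)c(OC)c1 | intermediate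
9 | (E)-1-[3-methoxy-4-(triisopropylsilyloxy)phenyl]-3-[3-methoxy-4-(triisopropylsilyloxy)benzyl]-2-methylbuta-1,3-diene | C=C(Cc1ccc(O[Si](C(C)C)(C(C)C)C(C)C)c(OC)c1)/C(C)=C/c1ccc(O[Si](C(C)C)(C(C)C)C(C)C)c(OC)c1 | intermediate
10 | 5-bromovanillin (3-bromo-4-hydroxy-5-methoxybenzaldehyde) | COc1cc(C=O)cc(Br)c1O | starting material
11 | 3-bromo-4-hydroxy-5-methoxyphenyl formate | COc1cc(OC=O)cc(Br)c1O | intermediate (not isolated)
12 | 2-bromo-6-methoxybenzene-1,4-diol | COc1cc(O)cc(Br)c1O | intermediate
13 | 2-bromo-6-methoxy-1,4-benzoquinone | COC1=CC(=O)C=C(Br)C1=O | intermediate
14 | racemic cis-fused adduct, 8a-bromo-2-methoxy-7-methyl-8-[3-methoxy-4-(triisopropylsilyloxy)phenyl]-6-[3-methoxy-4-(triisopropylsilyloxy)benzyl]-4a,5,8,8a-tetrahydronaphthalene-1,4-dione (H-4a cis to Br-8a, C8 aryl trans to Br; one enantiomer drawn) | COC1=CC(=O)[C@@H]2CC(Cc3ccc(O[Si](C(C)C)(C(C)C)C(C)C)c(OC)c3)=C(C)[C@H](c3ccc(O[Si](C(C)C)(C(C)C)C(C)C)c(OC)c3)[C@]2(Br)C1=O | intermediate (not isolated)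
15 | racemic 2-methoxy-7-methyl-8-[3-methoxy-4-(triisopropylsilyloxy)phenyl]-6-[3-methoxy-4-(triisopropylsilyloxy)benzyl]-5,8-dihydronaphthalene-1,4-dione | COC1=CC(=O)C2=C(C1=O)C(c1ccc(O[Si](C(C)C)(C(C)C)C(C)C)c(OC)c1)C(C)=C(Cc1ccc(O[Si](C(C)C)(C(C)C)C(C)C)c(OC)c1)C2 | intermediate
16 | 2-methoxy-7-methyl-8-[3-methoxy-4-(triisopropylsilyloxy)phenyl]-6-[3-methoxy-4-(triisopropylsilyloxy)benzyl]naphthalene-1,4-diol | COc1cc(O)c2cc(Cc3ccc(O[Si](C(C)C)(C(C)C)C(C)C)c(OC)c3)c(C)c(-c3ccc(O[Si](C(C)C)(C(C)C)C(C)C)c(OC)c3)c2c1O | intermediate (not isolated)
17 | O,O'-bis(triisopropylsilyl)larreantin | COC1=CC(=O)c2cc(Cc3ccc(O[Si](C(C)C)(C(C)C)C(C)C)c(OC)c3)c(C)c(-c3ccc(O[Si](C(C)C)(C(C)C)C(C)C)c(OC)c3)c2C1=O | intermediate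
18 | larreantin, 8-(4-hydroxy-3-methoxyphenyl)-6-(4-hydroxy-3-methoxybenzyl)-2-methoxy-7-methylnaphthalene-1,4-dione | COC1=CC(=O)c2cc(Cc3ccc(O)c(OC)c3)c(C)c(-c3ccc(O)c(OC)c3)c2C1=O | target

## Step count and least certain steps

Total step count: 10. Longest linear sequence: 7 steps (steps 1, 2, 3, 5, 8, 9, 10); steps 4, 6 and 7 are convergent branches.

**Step 8 (key step).** The bond between the aryl-bearing diene terminus and the bromine-bearing quinone carbon creates a congested quaternary centre, so the cycloaddition may be slow. Electron transfer between the electron-rich diene and the oxidising quinone, diene oligomerisation, and consumption of 13 as an oxidant for already formed 16 could then compete, and the deactivating methoxy group could erode the orientation. The fallback changes the dienophile and moves the methoxy group to the end. It sets out from 9 and uses commercial 2,6-dibromo-1,4-benzoquinone, which is more electrophilic, has two equivalent C=C bonds and is oriented by bromine alone. Cycloaddition (NaHCO3, toluene, 23 → 50 °C) would give the cis-fused dibromo adduct F1, which loses HBr to the racemic 2-bromo-5,8-dihydronaphthalene-1,4-dione F2. Acid-catalysed tautomerisation (p-TsOH, CH2Cl2) would lead to the 2-bromonaphthalene-1,4-diol F3, and Ag2O would oxidise it to the 2-bromo-1,4-naphthoquinone F4. Ipso addition–elimination of methoxide at the bromine-bearing C2 (NaOMe, 1.05 equiv, MeOH/THF, 0 °C) would then return to the route at 17.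

**Step 3.** Regiocontrol of the borylcupration could be eroded, because the electron-donating silyloxy group makes the benzylic C–Cu intermediate less favoured, and the boronate could suffer protodeboronation on purification. The fallback builds the trisubstituted alkene by carbometalation instead of hydroboration and also bypasses steps 2 and 5. It sets out from 8 and 2. Negishi coupling of 8 with ethynylzinc bromide (from ethynylmagnesium bromide and ZnBr2; Pd(PPh3)4, THF) would give the enyne [2-methoxy-4-(2-methylidenebut-3-yn-1-yl)phenoxy]triisopropylsilane F5. Zirconium-catalysed carboalumination (AlMe3, Cp2ZrCl2 10 mol %, CH2Cl2, 0 → 23 °C) adds methyl to the internal and aluminium to the terminal alkyne carbon in syn fashion, giving the (E)-dienyl dimethylalane F6 (not isolated). Coupling of F6 with 2 (Pd(PPh3)4, ZnCl2, THF, 50 °C) with retention would return to the route at 9.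

**Step 9.** Autoxidation or silver-mediated oxidation at the doubly activated C8–H and C5–H, or at the diarylmethane carbon, could compete with the prototropic shift, and the amine could degrade the methoxy ene-dione. The fallback replaces the tautomerisation–oxidation pair by a direct hydride-abstraction dehydrogenation. It sets out from 15, which would be treated with 2,3-dichloro-5,6-dicyano-1,4-benzoquinone (1.05 equiv, CH2Cl2, 0 °C); loss of hydride from C8 and of a proton from C5 would aromatise ring B and return to the route at 17. No new compound is formed on this path (F0).

**Step 10.** Phenoxide liberated by fluoride could attack the methoxyquinone of another molecule (conjugate addition or displacement of methoxide), or the bulky silyl groups could be cleaved incompletely. The fallback removes the silyl groups at the non-electrophilic hydroquinone oxidation level. It sets out from 17, which would be reduced with Na2S2O4 (EtOAc/H2O) to 16. Desilylation of 16 with Bu4NF (THF, argon) would give the tetraphenol 8-(4-hydroxy-3-methoxyphenyl)-6-(4-hydroxy-3-methoxybenzyl)-2-methoxy-7-methylnaphthalene-1,4-diol F7. Selective oxidation of its hydroquinone ring, which is far more easily oxidised than the guaiacyl phenols, with FeCl3 (aq.) or air would return to the route at 18.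

## Further compounds

F1 | step 8 | racemic cis-fused adduct, 2,8a-dibromo-7-methyl-8-[3-methoxy-4-(triisopropylsilyloxy)phenyl]-6-[3-methoxy-4-(triisopropylsilyloxy)benzyl]-4a,5,8,8a-tetrahydronaphthalene-1,4-dione (one enantiomer drawn) | BrC1=CC(=O)[C@@H]2CC(Cc3ccc(O[Si](C(C)C)(C(C)C)C(C)C)c(OC)c3)=C(C)[C@H](c3ccc(O[Si](C(C)C)(C(C)C)C(C)C)c(OC)c3)[C@]2(Br)C1=O
F2 | step 8 | racemic 2-bromo-7-methyl-8-[3-methoxy-4-(triisopropylsilyloxy)phenyl]-6-[3-methoxy-4-(triisopropylsilyloxy)benzyl]-5,8-dihydronaphthalene-1,4-dione | BrC1=CC(=O)C2=C(C1=O)C(c1ccc(O[Si](C(C)C)(C(C)C)C(C)C)c(OC)c1)C(C)=C(Cc1ccc(O[Si](C(C)C)(C(C)C)C(C)C)c(OC)c1)C2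
F3 | step 8 | 2-bromo-7-methyl-8-[3-methoxy-4-(triisopropylsilyloxy)phenyl]-6-[3-methoxy-4-(triisopropylsilyloxy)benzyl]naphthalene-1,4-diol | Brc1cc(O)c2cc(Cc3ccc(O[Si](C(C)C)(C(C)C)C(C)C)c(OC)c3)c(C)c(-c3ccc(O[Si](C(C)C)(C(C)C)C(C)C)c(OC)c3)c2c1O
F4 | step 8 | 2-bromo-7-methyl-8-[3-methoxy-4-(triisopropylsilyloxy)phenyl]-6-[3-methoxy-4-(triisopropylsilyloxy)benzyl]naphthalene-1,4-dione | BrC1=CC(=O)c2cc(Cc3ccc(O[Si](C(C)C)(C(C)C)C(C)C)c(OC)c3)c(C)c(-c3ccc(O[Si](C(C)C)(C(C)C)C(C)C)c(OC)c3)c2C1=O
F5 | step 3 | [2-methoxy-4-(2-methylidenebut-3-yn-1-yl)phenoxy]triisopropylsilane | C#CC(=C)Cc1ccc(O[Si](C(C)C)(C(C)C)C(C)C)c(OC)c1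
F6 | step 3 | dimethyl{(1E)-4-[3-methoxy-4-(triisopropylsilyloxy)phenyl]-2-methyl-3-methylidenebut-1-en-1-yl}alumane | C[Al](C)/C=C(C)/C(=C)Cc1ccc(O[Si](C(C)C)(C(C)C)C(C)C)c(OC)c1
F0 | step 9 | none | none
F7 | step 10 | 8-(4-hydroxy-3-methoxyphenyl)-6-(4-hydroxy-3-methoxybenzyl)-2-methoxy-7-methylnaphthalene-1,4-diol | COc1cc(O)c2cc(Cc3ccc(O)c(OC)c3)c(C)c(-c3ccc(O)c(OC)c3)c2c1O
A1 | alternative 1 | 3-[3-methoxy-4-(methoxymethoxy)phenyl]prop-2-yn-1-yl (E)-3-(2,4,5-trimethoxyphenyl)prop-2-enoate | COCOc1ccc(C#CCOC(=O)/C=C/c2cc(OC)c(OC)cc2OC)cc1OC
A2 | alternative 1 | 8-[3-methoxy-4-(methoxymethoxy)phenyl]-1,2,4-trimethoxynaphthalene fused at C6/C7 to a gamma-lactone (carbonyl on C6, CH2O on C7) | COc1cc(OC)c2cc3C(=O)OCc3c(-c3ccc(OCOC)c(OC)c3)c2c1OC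
A3 | alternative 2 | 4-[4-(benzyloxy)-3-methoxyphenyl]-1-(2,4,5-trimethoxyphenyl)but-3-yn-2-one | COc1cc(OC)c(CC(=O)C#Cc2ccc(OCc3ccccc3)c(OC)c2)cc1OC
A4 | alternative 2 | 8-[4-(benzyloxy)-3-methoxyphenyl]-7-iodo-1,2,4-trimethoxynaphthalen-6-ol | COc1cc(OC)c2cc(O)c(I)c(-c3ccc(OCc4ccccc4)c(OC)c3)c2c1OC
A5 | alternative 3 | 1-{2-[4-(benzyloxy)-3-methoxyphenyl]-4-[4-(benzyloxy)-3-methoxybenzyl]-6-iodo-3-methylphenyl}-2-methoxyprop-2-en-1-one | C=C(OC)C(=O)c1c(I)cc(Cc2ccc(OCc3ccccc3)c(OC)c2)c(C)c1-c1ccc(OCc2ccccc2)c(OC)c1
A6 | alternative 3 | O,O-dibenzyl larreantin | COC1=CC(=O)c2cc(Cc3ccc(OCc4ccccc4)c(OC)c3)c(C)c(-c3ccc(OCc4ccccc4)c(OC)c3)c2C1=O
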